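## Retrosynthetic overview

1. The E-allylic acetate (C13=C14, halimane numbering) comes last, by cross-metathesis of a 3-methylbut-3-enyl side chain with allyl acetate; that alkene comes from a Wittig reaction on a methyl ketone.
2. Ring A is closed by the key step: a hydrogen-atom-transfer radical cycloisomerisation of an α-substituted acrylic acid onto a ring B cyclohexene. It forms C4–C5, the C4 quaternary centre and the C1=C10 alkene in one operation.
3. The radical precursor is assembled by B-alkyl Suzuki coupling (C10–C1) of a ring B enol triflate with a five-carbon acrylate piece.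
4. The ring B stereocentres C8 and C9 come from asymmetric conjugate methylation of 2-methylcyclohex-2-enone with enolate alkylation by a masked 3-oxobutyl group.
5. Ring order: ring B is bought as the cyclohexenone; ring A is formed last on it.

Assumption: 1,3-dichlorobut-2-ene is sold as an E/Z mixture; it is drawn as the E isomer, and the geometry is erased in step 3.

## Route

Step 1
Reactants: 1 2-methylcyclohex-2-en-1-one; 2 (E)-1,3-dichlorobut-2-ene
Product: 4 (2R,3S)-2-[(2E)-3-chlorobut-2-en-1-yl]-2,3-dimethylcyclohexan-1-one, via bromomagnesium enolate 3 (not isolated)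
Conditions: MeMgBr, Cu(OTf)2 (3 mol %), chiral N-heterocyclic carbene ligand (4 mol %, enantiomer giving 3S), Et2O, −30 °C; then 2, HMPA, THF, −30 → 23 °C
Reagents that add atoms: methylmagnesium bromide, C[Mg]Br
Why: Copper-catalysed asymmetric conjugate addition sets C3 (S) under ligand control, and the bromomagnesium enolate is C-alkylated by the allylic chloride anti to the new C3 methyl group (tandem conjugate addition–enolate alkylation), which sets the quaternary C2 (R).

Step 2
Reactants: 4 (2R,3S)-2-[(2E)-3-chlorobut-2-en-1-yl]-2,3-dimethylcyclohexan-1-one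
Product: 5 (5S,6R)-6-[(2E)-3-chlorobut-2-en-1-yl]-5,6-dimethylcyclohex-1-en-1-yl trifluoromethanesulfonate
Conditions: KN(SiMe3)2, THF, −78 °C; PhNTf2, −78 → 0 °C
Reagents that add atoms: N-phenylbis(trifluoromethanesulfonimide), O=S(=O)(N(c1ccccc1)S(=O)(=O)C(F)(F)F)C(F)(F)F
Why: The ketone can enolise only toward its CH2 side because the other α-carbon is quaternary, so enol triflate formation gives a single regioisomer and touches no stereocentre.

Step 3
Reactants: 5 (5S,6R)-6-[(2E)-3-chlorobut-2-en-1-yl]-5,6-dimethylcyclohex-1-en-1-yl trifluoromethanesulfonate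
Product: 6 (5S,6R)-5,6-dimethyl-6-(3-oxobutyl)cyclohex-1-en-1-yl trifluoromethanesulfonate
Conditions: H2SO4 (90 %), CH2Cl2, 0 °C; then ice/H2O
Reagents that add atoms: water, O
Why: Acid hydrolysis of the vinyl chloride (Wichterle unmasking: Markovnikov protonation, capture of the α-chloro cation by water, loss of HCl) releases the methyl ketone, while the electron-poor enol triflate is inert to acid and no stereocentre is affected.

Step 4
Reactants: 7 methyl 2-(bromomethyl)prop-2-enoate; 8 vinylmagnesium bromide
Product: 9 methyl 2-methylidenepent-4-enoate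
Conditions: CuI (10 mol %), THF, −78 → 0 °C
Reagents that add atoms: none
Why: Copper-catalysed SN2′ allylic substitution (addition–elimination) of the bromomethyl acrylate by the vinyl Grignard reagent gives the skipped diene ester; no stereocentre is formed.

Step 5
Reactants: 6 (5S,6R)-5,6-dimethyl-6-(3-oxobutyl)cyclohex-1-en-1-yl trifluoromethanesulfonate; 9 methyl 2-methylidenepent-4-enoate
Product: 12 5-[(5S,6R)-5,6-dimethyl-6-(3-oxobutyl)cyclohex-1-en-1-yl]-2-methylidenepentanoic acid, via alkylborane 10 (not isolated), via methyl ester 11 (not isolated)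
Conditions: 9, 9-BBN (1.0 equiv), THF, 0 → 23 °C; then 6, PdCl2(dppf) (5 mol %), AsPh3, K3PO4 (3 M aq), DMF, 50 °C; then LiOH, MeOH/H2O, 23 °C; HCl work-up
Reagents that add atoms: 9-borabicyclo[3.3.1]nonane (boron stays only in 10), [BH]1C2CCCC1CCC2; lithium hydroxide, [Li+].[OH-]
Why: 9-BBN hydroborates the monosubstituted alkene of 9 at its terminus (the conjugated, electron-poor 1,1-disubstituted alkene is much slower), the B-alkyl Suzuki–Miyaura coupling joins that carbon to the enol triflate carbon without moving the ring alkene, and the unhindered acrylate ester is saponified in the same flask; the stereocentres are untouched.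

Step 6
Reactants: 12 5-[(5S,6R)-5,6-dimethyl-6-(3-oxobutyl)cyclohex-1-en-1-yl]-2-methylidenepentanoic acid
Product: 13 (1S,5R,6S,8aR)-1,5,6-trimethyl-5-(3-oxobutyl)-1,2,3,5,6,7,8,8a-octahydronaphthalene-1-carboxylic acid
Conditions: Co(dmgBF2)2(H2O)2 (7 mol %), H2 (6 atm), benzene, 50 °C
Reagents that add atoms: none
Why: Proposed new method: HCo(dmgBF2)2, formed from divalent cobalt and H2, transfers H• to the CH2 terminus of the α-substituted acrylic acid (the only activated alkene), the tertiary α-carboxy radical closes 6-endo on the ring CH= carbon (5-exo attack at the fully substituted carbon beside the quaternary centre is blocked) through a chair transition state with CO2H pseudoaxial and CH3 pseudoequatorial, on the face anti to the pseudoaxial 3-oxobutyl chain (this facial preference is expected to be modest), which sets C1 (S) and C8a (R), and divalent cobalt then takes H• back from the unhindered ring CH2 to place the alkene at C4=C4a; the closest known reaction types are the cobaloxime/H2 radical cycloisomerisation of dienes carrying α-substituted acrylates and catalytic chain transfer of methacrylate radicals.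

Step 7
Reactants: 13 (1S,5R,6S,8aR)-1,5,6-trimethyl-5-(3-oxobutyl)-1,2,3,5,6,7,8,8a-octahydronaphthalene-1-carboxylic acid
Product: 14 (1S,5R,6S,8aR)-1,5,6-trimethyl-5-(3-methylbut-3-en-1-yl)-1,2,3,5,6,7,8,8a-octahydronaphthalene-1-carboxylic acid
Conditions: Ph3PCH3Br, KOtBu (3.5 equiv), THF, 0 → 23 °C
Reagents that add atoms: methyltriphenylphosphonium bromide, C[P+](c1ccccc1)(c1ccccc1)c1ccccc1.[Br-]
Why: Wittig methylenation of the unhindered methyl ketone; the hindered carboxylate formed in the flask and the stereocentres are inert.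

Step 8
Reactants: 14 (1S,5R,6S,8aR)-1,5,6-trimethyl-5-(3-methylbut-3-en-1-yl)-1,2,3,5,6,7,8,8a-octahydronaphthalene-1-carboxylic acid; 15 allyl acetate
Product: 16 (1S,5R,6S,8aR)-5-[(3E)-5-acetoxy-3-methylpent-3-en-1-yl]-1,5,6-trimethyl-1,2,3,5,6,7,8,8a-octahydronaphthalene-1-carboxylic acid
Conditions: 15 (5 equiv), second-generation Hoveyda–Grubbs catalyst RuCl2(=CH-C6H4-2-OiPr)(H2IMes) (5 mol %), CH2Cl2, 40 °C
Reagents that add atoms: none
Why: Olefin cross-metathesis of the 1,1-disubstituted alkene with allyl acetate gives the trisubstituted allylic acetate with the E isomer favoured (about 3:1 expected; Z isomer removed on AgNO3-impregnated silica), while the hindered ring alkene and the free acid do not react.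

## Compound list

1 | 2-methylcyclohex-2-en-1-one | CC1=CCCCC1=O | starting material
2 | (E)-1,3-dichlorobut-2-ene | ClC/C=C(/Cl)C | starting material
3 | bromomagnesium (3S)-2,3-dimethylcyclohex-1-en-1-olate | CC1=C(O[Mg]Br)CCC[C@@H]1C | intermediate
4 | (2R,3S)-2-[(2E)-3-chlorobut-2-en-1-yl]-2,3-dimethylcyclohexan-1-one | Cl/C(C)=C/C[C@@]1(C)C(=O)CCC[C@@H]1C | intermediate
5 | (5S,6R)-6-[(2E)-3-chlorobut-2-en-1-yl]-5,6-dimethylcyclohex-1-en-1-yl trifluoromethanesulfonate | Cl/C(C)=C/C[C@@]1(C)C(OS(=O)(=O)C(F)(F)F)=CCC[C@@H]1C | intermediate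
6 | (5S,6R)-5,6-dimethyl-6-(3-oxobutyl)cyclohex-1-en-1-yl trifluoromethanesulfonate | CC(=O)CC[C@@]1(C)C(OS(=O)(=O)C(F)(F)F)=CCC[C@@H]1C | intermediate
7 | methyl 2-(bromomethyl)prop-2-enoate | COC(=O)C(=C)CBr | starting material
8 | vinylmagnesium bromide | C=C[Mg]Br | starting material
9 | methyl 2-methylidenepent-4-enoate | COC(=O)C(=C)CC=C | intermediate
10 | methyl 5-(9-borabicyclo[3.3.1]nonan-9-yl)-2-methylidenepentanoate | COC(=O)C(=C)CCCB1C2CCCC1CCC2 | intermediate
11 | methyl 5-[(5S,6R)-5,6-dimethyl-6-(3-oxobutyl)cyclohex-1-en-1-yl]-2-methylidenepentanoate | CC(=O)CC[C@@]1(C)C(CCCC(=C)C(=O)OC)=CCC[C@@H]1C | intermediate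
12 | 5-[(5S,6R)-5,6-dimethyl-6-(3-oxobutyl)cyclohex-1-en-1-yl]-2-methylidenepentanoic acid | CC(=O)CC[C@@]1(C)C(CCCC(=C)C(=O)O)=CCC[C@@H]1C | intermediate
13 | (1S,5R,6S,8aR)-1,5,6-trimethyl-5-(3-oxobutyl)-1,2,3,5,6,7,8,8a-octahydronaphthalene-1-carboxylic acid | CC(=O)CC[C@@]1(C)C2=CCC[C@](C)(C(=O)O)[C@@H]2CC[C@@H]1C | intermediate
14 | (1S,5R,6S,8aR)-1,5,6-trimethyl-5-(3-methylbut-3-en-1-yl)-1,2,3,5,6,7,8,8a-octahydronaphthalene-1-carboxylic acid | CC(=C)CC[C@@]1(C)C2=CCC[C@](C)(C(=O)O)[C@@H]2CC[C@@H]1C | intermediate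
15 | allyl acetate (prop-2-en-1-yl acetate) | CC(=O)OCC=C | starting material
16 | (1S,5R,6S,8aR)-5-[(3E)-5-acetoxy-3-methylpent-3-en-1-yl]-1,5,6-trimethyl-1,2,3,5,6,7,8,8a-octahydronaphthalene-1-carboxylic acid | CC(=O)OC/C=C(\C)CC[C@@]1(C)C2=CCC[C@](C)(C(=O)O)[C@@H]2CC[C@@H]1C | target

## Step count

Total: 8 steps. Longest linear sequence: 7 steps (1, 2, 3, 5, 6, 7, 8); step 4 is a one-step side branch.

## Steps most likely to fail, with fallbacks

**Step 6 (radical cycloisomerisation).** This is the weakest step. The two faces of the ring alkene differ only by CH3 versus CH2R on the neighbouring quaternary carbon, so the C8a epimer may form in a comparable amount. The return of H• may also give some tetrasubstituted C4a=C8a alkene, and the acrylate may isomerise unproductively before it cyclises.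
Fallback: set out from 6. Suzuki–Miyaura vinylation with potassium vinyltrifluoroborate (PdCl2(dppf), Cs2CO3, THF/H2O) gives the diene 4-[(1R,6S)-2-ethenyl-1,6-dimethylcyclohex-2-en-1-yl]butan-2-one F1. A Diels–Alder reaction of F1 with methacrolein under a chiral oxazaborolidinium Lewis acid (catalyst-controlled face, formyl group endo) gives (1S,5R,6S,8aR)-1,5,6-trimethyl-5-(3-oxobutyl)-1,2,3,5,6,7,8,8a-octahydronaphthalene-1-carbaldehyde F2. Pinnick oxidation (NaClO2, NaH2PO4, 2-methylbut-2-ene) brings the route back at 13. The diene's intrinsic bias may oppose the needed face here too, so the catalyst has to override it.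

**Step 1 (asymmetric conjugate methylation with alkylation).** Methyl Grignard reagents are the least selective nucleophiles in copper-catalysed conjugate addition, and the hindered enolate may alkylate slowly.
Fallback: set out from 1. MeLi addition gives racemic 1,2-dimethylcyclohex-2-en-1-ol F3, and oxidative transposition with pyridinium chlorochromate gives 2,3-dimethylcyclohex-2-en-1-one F4. Asymmetric copper hydride conjugate reduction (Cu(OAc)2, chiral bisphosphine, PhMe2SiH) then sets the same centre by hydride delivery and gives {[(3S)-2,3-dimethylcyclohex-1-en-1-yl]oxy}dimethyl(phenyl)silane F5. Cleavage of F5 with MeLi followed by 2 and HMPA brings the route back at 4.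

**Step 8 (cross-metathesis).** The E/Z ratio of trisubstituted allylic acetates from this reaction is only moderate, and the isomers are hard to separate.
Fallback: set out from 13. LDA, ClP(O)(OEt)2, then more LDA converts the methyl ketone into the alkyne (1S,5R,6S,8aR)-5-(but-3-yn-1-yl)-1,5,6-trimethyl-1,2,3,5,6,7,8,8a-octahydronaphthalene-1-carboxylic acid F6. Cp2ZrCl2-catalysed syn-methylalumination with Me3Al and quench with paraformaldehyde gives, with E geometry fixed by the syn addition, (1S,5R,6S,8aR)-5-[(3E)-5-hydroxy-3-methylpent-3-en-1-yl]-1,5,6-trimethyl-1,2,3,5,6,7,8,8a-octahydronaphthalene-1-carboxylic acid F7. Acetylation (Ac2O, pyridine, aqueous work-up) brings the route back at 16.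

## Further compounds

F1 | step 6 | 4-[(1R,6S)-2-ethenyl-1,6-dimethylcyclohex-2-en-1-yl]butan-2-one | CC(=O)CC[C@@]1(C)C(C=C)=CCC[C@@H]1C
F2 | step 6 | (1S,5R,6S,8aR)-1,5,6-trimethyl-5-(3-oxobutyl)-1,2,3,5,6,7,8,8a-octahydronaphthalene-1-carbaldehyde | CC(=O)CC[C@@]1(C)C2=CCC[C@](C)(C=O)[C@@H]2CC[C@@H]1C
F3 | step 1 | 1,2-dimethylcyclohex-2-en-1-ol (racemic) | CC1=CCCCC1(C)O
F4 | step 1 | 2,3-dimethylcyclohex-2-en-1-one | CC1=C(C)C(=O)CCC1
F5 | step 1 | {[(3S)-2,3-dimethylcyclohex-1-en-1-yl]oxy}dimethyl(phenyl)silane | CC1=C(O[Si](C)(C)c2ccccc2)CCC[C@@H]1C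
F6 | step 8 | (1S,5R,6S,8aR)-5-(but-3-yn-1-yl)-1,5,6-trimethyl-1,2,3,5,6,7,8,8a-octahydronaphthalene-1-carboxylic acid | C#CCC[C@@]1(C)C2=CCC[C@](C)(C(=O)O)[C@@H]2CC[C@@H]1C
F7 | step 8 | (1S,5R,6S,8aR)-5-[(3E)-5-hydroxy-3-methylpent-3-en-1-yl]-1,5,6-trimethyl-1,2,3,5,6,7,8,8a-octahydronaphthalene-1-carboxylic acid | OC/C=C(\C)CC[C@@]1(C)C2=CCC[C@](C)(C(=O)O)[C@@H]2CC[C@@H]1C
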